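**Plan**
- Numbering: C1 is the ester carbonyl carbon, C28 the terminal methyl. The retrosynthesis cuts, in order, the phenolic O–acetyl bond (protection), the C11–C12 CH2–CH2 bond of the acyl chain, and the C1(=O)–O ester bond to tyrosol.
- Enabling feature: C2–C28 is an unbranched, unfunctionalised polymethylene run. The C11–C12 bond is flanked only by CH2 groups and lies ten bonds or more from the ester and the benzene ring. Both halves are therefore plain primary alkyl radicals, available by decarboxylation of dodecanedioic acid (C1–C11) and stearic acid (C12–C28).
- Forward: a lipase joins tyrosol through its primary OH to the C12 diacid, and the phenol is then acetylated. A crossed Kolbe electrolysis with stearic acid then joins the chain at C11–C12 with the tyrosyl ester already in place, and aminolysis of the aryl acetate frees the phenol.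
- The ester bond is made on a small, soluble C12 piece, so the waxy C28 acid is never prepared or handled. No ring is formed.
- Stereochemistry: none to set.

Key step: step 3

Remark: the target has no stereogenic element (it is achiral), so "single enantiomer" requires no stereocontrol. Tyrosol, dodecanedioic acid and stearic acid are taken as commercial.

**Step 1**
Reactants: 1 tyrosol [4-(2-hydroxyethyl)phenol]; 2 dodecanedioic acid
Product: 3 12-[2-(4-hydroxyphenyl)ethoxy]-12-oxododecanoic acid
Conditions: 2 (4 equiv), Novozym 435 (immobilised Candida antarctica lipase B), 4 Å MS, 2-methyl-2-butanol, 60 °C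
Reagents that add atoms: none
Why: Lipase-catalysed direct esterification should acylate only the primary aliphatic OH of 1, because the acyl-enzyme does not accept phenols as nucleophiles; the fourfold excess of the symmetrical diacid biases the statistics towards the monoester, and the sieves remove the water formed.

**Step 2**
Reactants: 3 12-[2-(4-hydroxyphenyl)ethoxy]-12-oxododecanoic acid
Product: 5 12-[2-(4-acetoxyphenyl)ethoxy]-12-oxododecanoic acid, via mixed acetic anhydride 4 (not isolated)
Conditions: Ac2O (3 equiv), pyridine, CH2Cl2, 0 °C to rt; then H2O, THF, rt
Reagents that add atoms: acetic anhydride CC(=O)OC(C)=O; water O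
Why: Pyridine-mediated O-acetylation of the phenol with acetic anhydride is a standard acylation; the carboxyl group is transiently converted into the mixed anhydride 4, which is far more electrophilic than the aryl acetate or the alkyl ester and should be hydrolysed back to the acid during the aqueous stir.

**Step 3**
Reactants: 5 12-[2-(4-acetoxyphenyl)ethoxy]-12-oxododecanoic acid; 6 stearic acid (octadecanoic acid)
Product: 7 2-(4-acetoxyphenyl)ethyl octacosanoate (O-acetylbongardol)
Conditions: 6 (4 equiv, pre-mixed with KOH, 0.05 equiv per CO2H), MeOH/hexane, 40–45 °C, Pt anode/Pt cathode, undivided cell, constant current ca. 0.25 A cm–2, periodic polarity reversal, stopped while still weakly acidic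
Reagents that add atoms: none
Why: On platinum at high current density the carboxylates of 5 and 6 are each oxidised by one electron to acyloxy radicals that lose CO2, and the resulting primary radicals •(CH2)10CO2R and n-C17H35• combine in the anode layer to form the C11–C12 bond, while protons are reduced to H2 at the cathode. The closest known reaction type is the crossed (mixed) Kolbe electrolysis of a fatty acid with an α,ω-diacid half-ester, the classical chain-extension route to very-long-chain fatty esters. No ring is closed and no stereocentre is created. Cross-coupling over homo-coupling is secured statistically by the fourfold excess of cheap 6, and the expected by-products, tetratriacontane (a hydrocarbon) and the symmetrical C22 bis(aryl) diester, differ from 7 by a whole aryl ester unit in polarity and should separate on silica or by crystallisation. Radical coupling over further oxidation to carbocations (Hofer–Moest path) is favoured because both radicals are unbranched primary alkyls without an α-heteroatom, and by the weakly acidic, partially neutralised methanol, smooth platinum and high current density. The O-acetyl group makes the arene about as hard to oxidise as a simple alkylbenzene (a ring type tolerated in Kolbe couplings of phenylalkanoic acids) and removes the phenolic O–H that would quench radicals, and the acid-buffered electrolyte contains no methoxide, so neither the aryl acetate nor the C1 ester should undergo methanolysis if the electrolysis is stopped before the medium turns alkaline.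

**Step 4**
Reactants: 7 2-(4-acetoxyphenyl)ethyl octacosanoate
Product: 8 bongardol [2-(4-hydroxyphenyl)ethyl octacosanoate]
Conditions: pyrrolidine (3 equiv), THF, rt to 35 °C; dilute aqueous acid work-up
Reagents that add atoms: none
Why: Chemoselective aminolysis of an aryl acetate: phenoxide is a far better leaving group than the alkoxide of the C1 ester, so a secondary amine near room temperature should remove only the O-acetyl group and leave the long-chain alkyl ester intact.

**Compound list**
1 | tyrosol, 4-(2-hydroxyethyl)phenol | OCCc1ccc(O)cc1 | starting material
2 | dodecanedioic acid | OC(=O)CCCCCCCCCCC(=O)O | starting material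
3 | 12-[2-(4-hydroxyphenyl)ethoxy]-12-oxododecanoic acid | OC(=O)CCCCCCCCCCC(=O)OCCc1ccc(O)cc1 | intermediate
4 | acetic 12-[2-(4-acetoxyphenyl)ethoxy]-12-oxododecanoic anhydride (mixed anhydride) | CC(=O)OC(=O)CCCCCCCCCCC(=O)OCCc1ccc(OC(C)=O)cc1 | intermediate (not isolated)
5 | 12-[2-(4-acetoxyphenyl)ethoxy]-12-oxododecanoic acid | OC(=O)CCCCCCCCCCC(=O)OCCc1ccc(OC(C)=O)cc1 | intermediate
6 | stearic acid (octadecanoic acid) | CCCCCCCCCCCCCCCCCC(=O)O | starting material
7 | 2-(4-acetoxyphenyl)ethyl octacosanoate (O-acetylbongardol) | CCCCCCCCCCCCCCCCCCCCCCCCCCCC(=O)OCCc1ccc(OC(C)=O)cc1 | intermediate
8 | bongardol, 2-(4-hydroxyphenyl)ethyl octacosanoate | CCCCCCCCCCCCCCCCCCCCCCCCCCCC(=O)OCCc1ccc(O)cc1 | target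

**Step count**
Total steps: 4. Longest linear sequence: 4 steps (1 → 3 → 5 → 7 → 8); stearic acid 6 enters at step 3.

**Steps most likely to fail**

1. Step 3 (crossed Kolbe electrolysis). Possible failures are passivation of the anode by waxy deposits, an unfavourable homo-/cross-coupling distribution, and anodic degradation or methanolysis of the aryl acetate part during the run. The fallback replaces the radical union by olefin metathesis; it sets out from 1 and returns to the route at 8.
   - 1 is esterified on its primary OH with 10-undecenoic acid (Novozym 435, 4 Å MS, 2-methyl-2-butanol, 60 °C) to give 2-(4-hydroxyphenyl)ethyl undec-10-enoate F1.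
   - Cross-metathesis of F1 with excess 1-nonadecene (Grubbs second-generation catalyst, CH2Cl2, 40 °C) should give 2-(4-hydroxyphenyl)ethyl octacos-10-enoate F2 as an E/Z mixture.
   - Hydrogenation of F2 (H2, Pd/C, EtOAc/THF) should deliver 8.

2. Step 1 (enzymatic mono-esterification of a symmetrical diacid). Possible failures are over-acylation to the bis-tyrosyl diester, slow turnover of the sparingly soluble diacid, and a difficult separation of the half-ester from excess diacid. The fallback uses a pre-differentiated diacid and chemical differentiation of the two hydroxyls; it sets out from 1, bypasses step 2, and returns at 5.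
   - 1 is acetylated selectively on the phenol via its phenoxide (Ac2O, aqueous NaOH, 0 °C) to give 4-(2-hydroxyethyl)phenyl acetate F3.
   - Steglich esterification of F3 with commercial 12-(tert-butoxy)-12-oxododecanoic acid (EDC·HCl, cat. DMAP, CH2Cl2, 0 °C to rt) should give 1-tert-butyl 12-[2-(4-acetoxyphenyl)ethyl] dodecanedioate F4.
   - Acidolysis of the tert-butyl ester of F4 (TFA, CH2Cl2, rt) should give 5.

3. Step 4 (selective removal of the O-acetyl group). Possible failures are sluggish reaction of the poorly soluble wax and competing cleavage of the C1 alkyl ester on forcing. The fallback gives up the selective deprotection and relies on enzymatic chemoselectivity for the ester bond; it sets out from 7 and returns at 8.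
   - Exhaustive saponification of 7 (KOH, EtOH/THF/H2O, reflux; then aqueous HCl) gives octacosanoic acid F5.
   - F5 is esterified with fresh 1 (Novozym 435, 4 Å MS, toluene/2-methyl-2-butanol, 70 °C), which acylates only the aliphatic OH and should give 8.

**Further compounds**
F1 | step 3 | 2-(4-hydroxyphenyl)ethyl undec-10-enoate | C=CCCCCCCCCC(=O)OCCc1ccc(O)cc1
F2 | step 3 | 2-(4-hydroxyphenyl)ethyl (E)-octacos-10-enoate (E/Z mixture expected) | CCCCCCCCCCCCCCCCC/C=C/CCCCCCCCC(=O)OCCc1ccc(O)cc1
F3 | step 1 | 4-(2-hydroxyethyl)phenyl acetate | CC(=O)Oc1ccc(CCO)cc1
F4 | step 1 | 1-tert-butyl 12-[2-(4-acetoxyphenyl)ethyl] dodecanedioate | CC(C)(C)OC(=O)CCCCCCCCCCC(=O)OCCc1ccc(OC(C)=O)cc1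
F5 | step 4 | octacosanoic acid | CCCCCCCCCCCCCCCCCCCCCCCCCCCC(=O)O
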